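**Plan**

- Enabling feature: the C12 hydroxyl lies on the same face of the five-membered ring (C8–C12) as the C8 side chain and 1,3 to the C7 oxygen. A carbonate on O7 can therefore reach C12 across a C11=C12 double bond through a six-membered ring.
- Retrosynthetic cuts, in order: C14=C15 (Z-Wittig); C10–Cl and the C9 carbonyl (chlorination, allylic oxidation); C12–O with C11–I (iodocarbonation from the O7 tert-butyl carbonate); C12–C13 (Stille coupling on an enol triflate); C7–C8 (aldol of cyclopentanone with a C1–C7 aldehyde); C3–C4 (Wittig on an L-threitol acetonide).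
- Forward: the C1–C7 chain is built on the tartrate-derived dioxolane and joined to cyclopentanone, which supplies the carbocycle. A two-carbon arm is coupled to C12, the iodocarbonation closes the only new ring (a cis-fused cyclic carbonate), and enone, chlorine and ω-chain follow.
- Stereochemistry: C5 and C6 come from L-tartaric acid, C7 and C8 from a catalyst-controlled anti aldol, C12 is relayed from C8 through the O7 tether, and both Z alkenes come from the Wittig reaction and from (Z)-hex-3-en-1-ol.

Key step: step 12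

Remark: prostanoid numbering is used throughout (C1 ester carbon, C8–C12 ring, C13–C20 ω-chain); the C12 arm is carried through the cyclisation as a 2-(tert-butyldimethylsilyloxy)ethyl group and C5/C6 as the isopropylidene acetal, both spectators in the key step.

**Route**

Step 1
Reactants: 1 (4S,5S)-2,2-dimethyl-1,3-dioxolane-4,5-dimethanol
Product: 2 [(4S,5S)-5-(benzyloxymethyl)-2,2-dimethyl-1,3-dioxolan-4-yl]methanol
Conditions: NaH (1.0 equiv), BnBr (1.0 equiv), Bu4NI (cat.), THF, 0 °C to rt
Reagents that add atoms: benzyl bromide, BrCc1ccccc1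
Why: Williamson monobenzylation of a C2-symmetric diol whose two hydroxyls are equivalent, so only the statistical diether has to be removed and no stereocentre is touched.

Step 2
Reactants: 2 monobenzyl ether
Product: 3 (4R,5S)-5-(benzyloxymethyl)-2,2-dimethyl-1,3-dioxolane-4-carbaldehyde
Conditions: Dess–Martin periodinane, pyridine, CH2Cl2, 0 °C to rt
Reagents that add atoms: none
Why: Dess–Martin oxidation of the primary alcohol should give the aldehyde without epimerisation, the trans-substituted dioxolane aldehyde being the more stable epimer in any case.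

Step 3
Reactants: 3 benzyl-protected threose acetonide; 4 (2-carboxyethyl)triphenylphosphonium bromide
Product: 7 methyl (3Z)-4-[(4S,5S)-5-(benzyloxymethyl)-2,2-dimethyl-1,3-dioxolan-4-yl]but-3-enoate, via phosphorus ylide 5 (not isolated), via sodium carboxylate 6 (not isolated)
Conditions: 4, NaHMDS (2 equiv per 4), THF, −78 to 0 °C; add 3, −78 °C to rt; then MeI, DMF, rt
Reagents that add atoms: iodomethane, CI
Why: Wittig olefination with the carboxylate-bearing unstabilised ylide (the carboxylate suppresses retro-Michael loss of the phosphine) adds C1–C3 and O-methylation of the carboxylate in the same flask gives the ester; the Z geometry expected is irrelevant because the alkene is hydrogenated next.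

Step 4
Reactants: 7 unsaturated benzyl ether ester
Product: 8 methyl 4-[(4S,5S)-5-(hydroxymethyl)-2,2-dimethyl-1,3-dioxolan-4-yl]butanoate
Conditions: H2 (1 atm), 10% Pd/C, EtOAc/MeOH, rt
Reagents that add atoms: none
Why: catalytic hydrogenation should saturate the C3=C4 alkene and hydrogenolyse the benzyl ether in one operation while acetonide and ester stay intact.

Step 5
Reactants: 8 C7 alcohol
Product: 9 methyl 4-[(4S,5R)-5-formyl-2,2-dimethyl-1,3-dioxolan-4-yl]butanoate
Conditions: Dess–Martin periodinane, pyridine, CH2Cl2, 0 °C to rt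
Reagents that add atoms: none
Why: Dess–Martin oxidation should give the α-alkoxy C7 aldehyde without epimerisation at C6, the trans-dioxolane aldehyde being the preferred epimer.

Step 6
Reactants: 9 C1–C7 aldehyde; 10 cyclopentanone
Product: 11 methyl 4-[(4S,5S)-5-[(R)-hydroxy[(1S)-2-oxocyclopentyl]methyl]-2,2-dimethyl-1,3-dioxolan-4-yl]butanoate
Conditions: 10 (5 equiv), trans-4-(tert-butyldimethylsilyloxy)-L-proline (10 mol %), H2O (3 equiv), rt
Reagents that add atoms: none
Why: proline-type enamine aldol in which the anti-enamine of cyclopentanone attacks the Re face of the aldehyde under hydrogen-bond direction by the catalyst's carboxylic acid, which should give the anti aldol with 8S and 7R, the catalyst and not the C6 alkoxy centre selecting the aldehyde face (the pairing of L-proline with (R)-O-isopropylidene-glyceraldehyde-type acceptors).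

Step 7
Reactants: 11 anti aldol
Product: 12 methyl 4-[(4S,5R)-5-[(R)-(tert-butoxycarbonyloxy)[(1S)-2-oxocyclopentyl]methyl]-2,2-dimethyl-1,3-dioxolan-4-yl]butanoate
Conditions: Boc2O (1.5 equiv), DMAP (0.2 equiv), MeCN, 0 °C to rt
Reagents that add atoms: di-tert-butyl dicarbonate, CC(C)(C)OC(=O)OC(=O)OC(C)(C)C
Why: DMAP-catalysed O-acylation with Boc2O installs the tert-butyl carbonate that later serves as internal nucleophile, under conditions mild enough to avoid retro-aldol cleavage or β-elimination.

Step 8
Reactants: 12 β-carbonate ketone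
Product: 13 methyl 4-[(4S,5R)-5-[(R)-(tert-butoxycarbonyloxy)[(1S)-2-(trifluoromethylsulfonyloxy)cyclopent-2-en-1-yl]methyl]-2,2-dimethyl-1,3-dioxolan-4-yl]butanoate
Conditions: KHMDS (1.1 equiv) added to 12 and PhNTf2 (1.2 equiv), THF, −78 °C
Reagents that add atoms: N-phenylbis(trifluoromethanesulfonimide), O=S(=O)(N(c1ccccc1)S(=O)(=O)C(F)(F)F)C(F)(F)F
Why: kinetic deprotonation at the unhindered C11 methylene rather than the tertiary C8–H, with internal O-triflation of the enolate, should give the less substituted enol triflate and leave C8 and the carbonate untouched.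

Step 9
Reactants: 13 enol triflate; 14 tributyl(vinyl)stannane
Product: 15 methyl 4-[(4S,5R)-5-[(R)-(tert-butoxycarbonyloxy)[(1R)-2-ethenylcyclopent-2-en-1-yl]methyl]-2,2-dimethyl-1,3-dioxolan-4-yl]butanoate
Conditions: 14 (1.3 equiv), Pd(PPh3)4 (5 mol %), LiCl (3 equiv), THF, 65 °C
Reagents that add atoms: none
Why: Stille coupling of a cycloalkenyl triflate with a vinylstannane forms the C12–C13 bond without moving the ring alkene, and the homoallylic carbonate cannot ionise to a π-allyl complex.

Step 10
Reactants: 15 diene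
Product: 17 methyl 4-[(4S,5R)-5-[(R)-(tert-butoxycarbonyloxy)[(1R)-2-(2-hydroxyethyl)cyclopent-2-en-1-yl]methyl]-2,2-dimethyl-1,3-dioxolan-4-yl]butanoate, via alkylborane 16 (not isolated)
Conditions: 9-BBN (1.3 equiv), THF, 0 °C to rt; then aq. NaOAc, 30% H2O2, 0 °C to rt
Reagents that add atoms: hydrogen peroxide, OO
Why: hydroboration–oxidation in which 9-BBN adds anti-Markovnikov to the unhindered terminal vinyl group and not to the trisubstituted ring alkene, with buffered peroxide work-up that spares carbonate and ester, should give the C14 primary alcohol.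

Step 11
Reactants: 17 primary alcohol
Product: 18 methyl 4-[(4S,5R)-5-[(R)-(tert-butoxycarbonyloxy)[(1R)-2-[2-(tert-butyldimethylsilyloxy)ethyl]cyclopent-2-en-1-yl]methyl]-2,2-dimethyl-1,3-dioxolan-4-yl]butanoate
Conditions: TBSCl, imidazole, CH2Cl2, rt
Reagents that add atoms: tert-butyldimethylsilyl chloride, CC(C)(C)[Si](C)(C)Cl
Why: standard silylation of the primary alcohol masks O14 so that it cannot compete as a nucleophile in the iodocyclisation and survives until the late oxidation.

Step 12
Reactants: 18 homoallylic tert-butyl carbonate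
Product: 19 methyl (5S,6R,7R,8S,11R,12R)-14-(tert-butyldimethylsilyloxy)-11-iodo-5,6-(isopropylidenedioxy)-7,12-(carbonyldioxy)-15,16,17,18,19,20-hexanorprostanoate
Conditions: IBr (1.5 equiv), toluene, −85 °C; quench aq. Na2S2O3/NaHCO3
Reagents that add atoms: iodine monobromide, IBr
Why: IBr reversibly forms an iodonium ion on the C11=C12 alkene of the cyclopentene, the carbonyl oxygen of the O7 tert-butyl carbonate opens it at the tertiary carbon C12 anti to iodine, and the resulting 1,3-dioxan-2-ylium ion loses its tert-butyl group as tert-butyl bromide to leave the cyclic carbonate. This is the iodocarbonate cyclisation of homoallylic tert-butyl carbonates in its low-temperature IBr form. The ring closes 6-exo-trig (C12 inside the new ring, C11 outside) and gives a 1,3-dioxan-2-one cis-fused to the cyclopentane. C12 is controlled by C8, because the short C8–C7–O tether reaches only the alkene face on which the C8–C7 bond lies, so O12 ends cis to the C8 side chain as in the target; C11 is set by anti addition, iodine trans to O12. The step needs regioselectivity for C12 over C11, facial selectivity and chemoselectivity over the ether oxygens; Markovnikov opening at the trisubstituted carbon together with 6-exo over 7-endo closure, the tether, and the higher nucleophilicity of the carbonate carbonyl in a substrate without a second alkene secure them.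

Step 13
Reactants: 19 iodocarbonate
Product: 21 methyl (5S,6S,7R,8S,12S)-14-(tert-butyldimethylsilyloxy)-7,12-dihydroxy-5,6-(isopropylidenedioxy)-15,16,17,18,19,20-hexanorprost-10-enoate, via allylic carbonate 20 (not isolated)
Conditions: DBU (3 equiv), toluene, 80 °C; then MeOH, K2CO3, rt
Reagents that add atoms: none
Why: E2 dehydroiodination with DBU (anti-periplanar hydrogen at C10, none at C12, so only the C10=C11 alkene can form) followed by base-catalysed methanolysis of the cyclic carbonate frees the C7 and C12 hydroxyls before any base-sensitive carbonyl exists at C9.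

Step 14
Reactants: 21 7,12-diol
Product: 22 methyl (5S,6R,7R,8S,12S)-14-(tert-butyldimethylsilyloxy)-5,6:7,12-bis(isopropylidenedioxy)-15,16,17,18,19,20-hexanorprost-10-enoate
Conditions: 2-methoxypropene (3 equiv), PPTS (5 mol %), CH2Cl2, 0 °C
Reagents that add atoms: 2-methoxypropene, COC(C)=C
Why: acid-catalysed acetalisation ties the syn-disposed C7/C12 diol into a cis-fused isopropylidene acetal, protecting in one operation the secondary hydroxyl and the tertiary allylic hydroxyl that a chromium(VI) oxidant would otherwise transpose.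

Step 15
Reactants: 22 bis-acetonide cyclopentene
Product: 23 methyl (5S,6R,7R,8S,12S)-14-(tert-butyldimethylsilyloxy)-5,6:7,12-bis(isopropylidenedioxy)-9-oxo-15,16,17,18,19,20-hexanorprost-10-enoate
Conditions: CrO3 (15 equiv), 3,5-dimethylpyrazole (15 equiv), CH2Cl2, −20 °C
Reagents that add atoms: chromium trioxide, O=[Cr](=O)=O
Why: allylic C–H oxidation with CrO3·3,5-dimethylpyrazole should convert the only allylic methylene (C9, C12 being quaternary) into the ketone, oxygenation at the C11 terminus being disfavoured by the adjacent quaternary centre.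

Step 16
Reactants: 23 enone
Product: 24 methyl (5S,6R,7R,8S,12R)-14-(tert-butyldimethylsilyloxy)-10-chloro-5,6:7,12-bis(isopropylidenedioxy)-9-oxo-15,16,17,18,19,20-hexanorprost-10-enoate
Conditions: PhICl2 (1.2 equiv), pyridine (4 equiv), CH2Cl2, 0 °C to rt
Reagents that add atoms: (dichloroiodo)benzene, ClI(Cl)c1ccccc1
Why: α-chlorination of the enone by addition of chlorine across C10=C11 and pyridine-mediated loss of HCl (the acidic C10–H is removed, chloride leaves from C11) should give the 2-chloroenone, no other alkene being present.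

Step 17
Reactants: 24 chloroenone silyl ether
Product: 25 methyl (5S,6R,7R,8S,12R)-10-chloro-14-hydroxy-5,6:7,12-bis(isopropylidenedioxy)-9-oxo-15,16,17,18,19,20-hexanorprost-10-enoate
Conditions: HF·pyridine, pyridine, THF, 0 °C to rt
Reagents that add atoms: none
Why: fluoride-mediated desilylation with buffered HF·pyridine removes the primary TBS ether while both isopropylidene acetals and the chloroenone are stable.

Step 18
Reactants: 25 primary alcohol
Product: 26 methyl (5S,6R,7R,8S,12R)-10-chloro-5,6:7,12-bis(isopropylidenedioxy)-9,14-dioxo-15,16,17,18,19,20-hexanorprost-10-enoate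
Conditions: Dess–Martin periodinane, pyridine, CH2Cl2, 0 °C
Reagents that add atoms: none
Why: Dess–Martin oxidation gives the C14 aldehyde under buffered, non-basic conditions that avoid β-elimination of O12.

Step 19
Reactants: 27 (Z)-hex-3-en-1-ol
Product: 28 (Z)-1-iodohex-3-ene
Conditions: I2, PPh3, imidazole, CH2Cl2, 0 °C to rt
Reagents that add atoms: iodine, II
Why: Appel-type iodination of the primary alcohol proceeds by SN2 displacement of the oxyphosphonium group and leaves the remote Z alkene untouched.

Step 20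
Reactants: 28 homoallylic iodide
Product: 29 [(Z)-hex-3-en-1-yl]triphenylphosphonium iodide
Conditions: PPh3, MeCN, reflux
Reagents that add atoms: triphenylphosphine, c1ccc(cc1)P(c1ccccc1)c1ccccc1
Why: SN2 quaternisation of triphenylphosphine by the primary iodide gives the Wittig salt.

Step 21
Reactants: 26 C14 aldehyde; 29 phosphonium iodide
Product: 31 methyl (5S,6R,7R,8S,12R,14Z,17Z)-10-chloro-5,6:7,12-bis(isopropylidenedioxy)-9-oxoprosta-10,14,17-trienoate, via phosphorus ylide 30 (not isolated)
Conditions: 29 (1.3 equiv), NaHMDS (1.25 equiv), THF, −78 to 0 °C; then 26, −78 to −20 °C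
Reagents that add atoms: none
Why: Wittig reaction of the unstabilised ylide (sodium base, low temperature) should form the C14=C15 alkene with Z selectivity through the kinetically favoured cis-oxaphosphetane, the aldehyde reacting far faster than the hindered C9 ketone and the C17 Z alkene coming unchanged from the leaf alcohol.

Step 22
Reactants: 31 bis-acetonide trienone
Product: 32 methyl (5S,6R,7R,8S,12R,14Z,17Z)-10-chloro-5,6,7,12-tetrahydroxy-9-oxoprosta-10,14,17-trienoate
Conditions: AcOH–H2O (4:1), 45 °C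
Reagents that add atoms: none
Why: mild acid hydrolysis of both isopropylidene acetals should free the four hydroxyls without dehydrating the β-hydroxy ketone, and the tertiary C12 alcohol cannot ionise because its allylic position is part of the electron-poor enone.

Step 23
Reactants: 32 tetraol
Product: 33 methyl (5S,6R,7R,8S,12R,14Z,17Z)-5,6,7-triacetoxy-10-chloro-12-hydroxy-9-oxoprosta-10,14,17-trienoate
Conditions: Ac2O, pyridine, DMAP (cat.), CH2Cl2, 0 °C to rt
Reagents that add atoms: acetic anhydride, CC(=O)OC(C)=O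
Why: acetylation with Ac2O/pyridine esterifies the three secondary hydroxyls at C5, C6 and C7 while the hindered tertiary C12 hydroxyl stays free, which gives the target.

**Compound list**

1 | (4S,5S)-2,2-dimethyl-1,3-dioxolane-4,5-dimethanol (2,3-O-isopropylidene-L-threitol) | OC[C@@H]1OC(C)(C)O[C@H]1CO | starting material
2 | [(4S,5S)-5-(benzyloxymethyl)-2,2-dimethyl-1,3-dioxolan-4-yl]methanol | c1ccccc1COC[C@@H]1OC(C)(C)O[C@H]1CO | intermediate
3 | (4R,5S)-5-(benzyloxymethyl)-2,2-dimethyl-1,3-dioxolane-4-carbaldehyde | c1ccccc1COC[C@@H]1OC(C)(C)O[C@H]1C=O | intermediate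
4 | (2-carboxyethyl)triphenylphosphonium bromide | OC(=O)CC[P+](c1ccccc1)(c1ccccc1)c1ccccc1.[Br-] | starting material
5 | sodium 3-(triphenylphosphoranylidene)propanoate (ylide, not isolated) | [Na+].[O-]C(=O)CC=P(c1ccccc1)(c1ccccc1)c1ccccc1 | intermediate
6 | sodium (3Z)-4-[(4S,5S)-5-(benzyloxymethyl)-2,2-dimethyl-1,3-dioxolan-4-yl]but-3-enoate (not isolated) | c1ccccc1COC[C@@H]1OC(C)(C)O[C@H]1/C=C\CC(=O)[O-].[Na+] | intermediate
7 | methyl (3Z)-4-[(4S,5S)-5-(benzyloxymethyl)-2,2-dimethyl-1,3-dioxolan-4-yl]but-3-enoate | c1ccccc1COC[C@@H]1OC(C)(C)O[C@H]1/C=C\CC(=O)OC | intermediate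
8 | methyl 4-[(4S,5S)-5-(hydroxymethyl)-2,2-dimethyl-1,3-dioxolan-4-yl]butanoate | OC[C@@H]1OC(C)(C)O[C@H]1CCCC(=O)OC | intermediate
9 | methyl 4-[(4S,5R)-5-formyl-2,2-dimethyl-1,3-dioxolan-4-yl]butanoate (C1–C7 aldehyde) | O=C[C@@H]1OC(C)(C)O[C@H]1CCCC(=O)OC | intermediate
10 | cyclopentanone | O=C1CCCC1 | starting material
11 | methyl 4-[(4S,5S)-5-[(R)-hydroxy[(1S)-2-oxocyclopentyl]methyl]-2,2-dimethyl-1,3-dioxolan-4-yl]butanoate (anti aldol, 7R,8S) | O=C1CCC[C@H]1[C@@H](O)[C@@H]2OC(C)(C)O[C@H]2CCCC(=O)OC | intermediate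
12 | methyl 4-[(4S,5R)-5-[(R)-(tert-butoxycarbonyloxy)[(1S)-2-oxocyclopentyl]methyl]-2,2-dimethyl-1,3-dioxolan-4-yl]butanoate | O=C1CCC[C@H]1[C@@H](OC(=O)OC(C)(C)C)[C@@H]2OC(C)(C)O[C@H]2CCCC(=O)OC | intermediate
13 | methyl 4-[(4S,5R)-5-[(R)-(tert-butoxycarbonyloxy)[(1S)-2-(trifluoromethylsulfonyloxy)cyclopent-2-en-1-yl]methyl]-2,2-dimethyl-1,3-dioxolan-4-yl]butanoate | O=S(=O)(OC1=CCC[C@H]1[C@@H](OC(=O)OC(C)(C)C)[C@@H]2OC(C)(C)O[C@H]2CCCC(=O)OC)C(F)(F)F | intermediate
14 | tributyl(vinyl)stannane | C=C[Sn](CCCC)(CCCC)CCCC | starting material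
15 | methyl 4-[(4S,5R)-5-[(R)-(tert-butoxycarbonyloxy)[(1R)-2-ethenylcyclopent-2-en-1-yl]methyl]-2,2-dimethyl-1,3-dioxolan-4-yl]butanoate | C=CC1=CCC[C@H]1[C@@H](OC(=O)OC(C)(C)C)[C@@H]2OC(C)(C)O[C@H]2CCCC(=O)OC | intermediate
16 | B-alkyl-9-borabicyclo[3.3.1]nonane adduct of 15, boron on C14 (not isolated) | C1CC2CCCC(C1)B2CCC3=CCC[C@H]3[C@@H](OC(=O)OC(C)(C)C)[C@@H]4OC(C)(C)O[C@H]4CCCC(=O)OC | intermediate
17 | methyl 4-[(4S,5R)-5-[(R)-(tert-butoxycarbonyloxy)[(1R)-2-(2-hydroxyethyl)cyclopent-2-en-1-yl]methyl]-2,2-dimethyl-1,3-dioxolan-4-yl]butanoate | OCCC1=CCC[C@H]1[C@@H](OC(=O)OC(C)(C)C)[C@@H]2OC(C)(C)O[C@H]2CCCC(=O)OC | intermediate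
18 | methyl 4-[(4S,5R)-5-[(R)-(tert-butoxycarbonyloxy)[(1R)-2-[2-(tert-butyldimethylsilyloxy)ethyl]cyclopent-2-en-1-yl]methyl]-2,2-dimethyl-1,3-dioxolan-4-yl]butanoate (precursor of the key step) | CC(C)(C)[Si](C)(C)OCCC1=CCC[C@H]1[C@@H](OC(=O)OC(C)(C)C)[C@@H]2OC(C)(C)O[C@H]2CCCC(=O)OC | intermediate
19 | methyl (5S,6R,7R,8S,11R,12R)-14-(tert-butyldimethylsilyloxy)-11-iodo-5,6-(isopropylidenedioxy)-7,12-(carbonyldioxy)-15,16,17,18,19,20-hexanorprostanoate (cis-fused iodocarbonate, product of the key step) | CC(C)(C)[Si](C)(C)OCC[C@@]12OC(=O)O[C@H]([C@@H]1CC[C@H]2I)[C@@H]3OC(C)(C)O[C@H]3CCCC(=O)OC | intermediate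
20 | methyl (5S,6R,7R,8S,12S)-14-(tert-butyldimethylsilyloxy)-5,6-(isopropylidenedioxy)-7,12-(carbonyldioxy)-15,16,17,18,19,20-hexanorprost-10-enoate (allylic carbonate, not isolated) | CC(C)(C)[Si](C)(C)OCC[C@@]12OC(=O)O[C@H]([C@@H]1CC=C2)[C@@H]3OC(C)(C)O[C@H]3CCCC(=O)OC | intermediate
21 | methyl (5S,6S,7R,8S,12S)-14-(tert-butyldimethylsilyloxy)-7,12-dihydroxy-5,6-(isopropylidenedioxy)-15,16,17,18,19,20-hexanorprost-10-enoate | CC(C)(C)[Si](C)(C)OCC[C@]1(O)C=CC[C@H]1[C@@H](O)[C@@H]2OC(C)(C)O[C@H]2CCCC(=O)OC | intermediate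
22 | methyl (5S,6R,7R,8S,12S)-14-(tert-butyldimethylsilyloxy)-5,6:7,12-bis(isopropylidenedioxy)-15,16,17,18,19,20-hexanorprost-10-enoate | CC(C)(C)[Si](C)(C)OCC[C@@]12OC(C)(C)O[C@H]([C@@H]1CC=C2)[C@@H]3OC(C)(C)O[C@H]3CCCC(=O)OC | intermediate
23 | methyl (5S,6R,7R,8S,12S)-14-(tert-butyldimethylsilyloxy)-5,6:7,12-bis(isopropylidenedioxy)-9-oxo-15,16,17,18,19,20-hexanorprost-10-enoate | CC(C)(C)[Si](C)(C)OCC[C@@]12OC(C)(C)O[C@H]([C@@H]1C(=O)C=C2)[C@@H]3OC(C)(C)O[C@H]3CCCC(=O)OC | intermediate
24 | methyl (5S,6R,7R,8S,12R)-14-(tert-butyldimethylsilyloxy)-10-chloro-5,6:7,12-bis(isopropylidenedioxy)-9-oxo-15,16,17,18,19,20-hexanorprost-10-enoate | CC(C)(C)[Si](C)(C)OCC[C@@]12OC(C)(C)O[C@H]([C@@H]1C(=O)C(Cl)=C2)[C@@H]3OC(C)(C)O[C@H]3CCCC(=O)OC | intermediate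
25 | methyl (5S,6R,7R,8S,12R)-10-chloro-14-hydroxy-5,6:7,12-bis(isopropylidenedioxy)-9-oxo-15,16,17,18,19,20-hexanorprost-10-enoate | OCC[C@@]12OC(C)(C)O[C@H]([C@@H]1C(=O)C(Cl)=C2)[C@@H]3OC(C)(C)O[C@H]3CCCC(=O)OC | intermediate
26 | methyl (5S,6R,7R,8S,12R)-10-chloro-5,6:7,12-bis(isopropylidenedioxy)-9,14-dioxo-15,16,17,18,19,20-hexanorprost-10-enoate (C14 aldehyde) | O=CC[C@@]12OC(C)(C)O[C@H]([C@@H]1C(=O)C(Cl)=C2)[C@@H]3OC(C)(C)O[C@H]3CCCC(=O)OC | intermediate
27 | (Z)-hex-3-en-1-ol | CC/C=C\CCO | starting material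
28 | (Z)-1-iodohex-3-ene | CC/C=C\CCI | intermediate
29 | [(Z)-hex-3-en-1-yl]triphenylphosphonium iodide | CC/C=C\CC[P+](c1ccccc1)(c1ccccc1)c1ccccc1.[I-] | intermediate
30 | [(Z)-hex-3-en-1-ylidene]triphenylphosphorane (ylide, not isolated) | CC/C=C\CC=P(c1ccccc1)(c1ccccc1)c1ccccc1 | intermediate
31 | methyl (5S,6R,7R,8S,12R,14Z,17Z)-10-chloro-5,6:7,12-bis(isopropylidenedioxy)-9-oxoprosta-10,14,17-trienoate | CC/C=C\C/C=C\C[C@@]12OC(C)(C)O[C@H]([C@@H]1C(=O)C(Cl)=C2)[C@@H]3OC(C)(C)O[C@H]3CCCC(=O)OC | intermediate
32 | methyl (5S,6R,7R,8S,12R,14Z,17Z)-10-chloro-5,6,7,12-tetrahydroxy-9-oxoprosta-10,14,17-trienoate | CC/C=C\C/C=C\C[C@]1(O)C=C(Cl)C(=O)[C@H]1[C@@H](O)[C@H](O)[C@H](CCCC(=O)OC)O | intermediate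
33 | methyl (5S,6R,7R,8S,12R,14Z,17Z)-5,6,7-triacetoxy-10-chloro-12-hydroxy-9-oxoprosta-10,14,17-trienoate (CNP0277476.1) | CC/C=C\C/C=C\C[C@]1(O)C=C(Cl)C(=O)[C@H]1[C@@H](OC(C)=O)[C@H](OC(C)=O)[C@H](CCCC(=O)OC)OC(C)=O | target

**Step count and risks**

Total step count: 23 (including the two steps that make phosphonium salt 29).
Longest linear sequence: 21 steps (steps 1–18 and 21–23).

Steps most likely to fail:

Step 6 (aldol). The enamine aldol may lose simple and facial selectivity. The small cyclopentanone enamine discriminates anti from syn transition states less well than six-membered donors, and the C6 alkoxy centre biases the aldehyde toward the opposite face, so catalyst control may be eroded and the wanted isomer would have to be separated from its diastereomers. The fallback replaces enamine catalysis by a Lewis-base-catalysed aldol of a preformed enolate with a closed transition state. It sets out from cyclopentanone 10, which is converted with TMSCl, Et3N and NaI in MeCN into 1-(trimethylsilyloxy)cyclopentene F1 and then, by silicon exchange with SiCl4 and catalytic Hg(OAc)2, into 1-(trichlorosilyloxy)cyclopentene F2. F2 should add to aldehyde 9 in the presence of a chiral stilbenediamine-derived phosphoramide (10 mol %, CH2Cl2, −78 °C) through a chair-like hexacoordinate siliconate, which favours the anti aldol with reagent control of the aldehyde face. Aqueous NaHCO3 work-up brings the route back at 11.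

Step 15 (allylic oxidation). The chromium oxidation may over-oxidise, attack C–H bonds next to oxygen, or oxygenate the transposed terminus C11 of the allylic intermediate. The fallback uses an ene/[2,3] allylic hydroxylation and a separate alcohol oxidation. It sets out from 22, which with catalytic SeO2 and t-BuOOH (CH2Cl2, rt) should give the C9 allylic alcohol F3. Only C9 carries allylic hydrogens (C12 is quaternary), so the oxygen can only end at C9 with the double bond back at C10=C11. The ene step must put selenium on the hindered C11, so it may be slow. Oxidation of F3 with MnO2 or Dess–Martin periodinane returns to the route at 23.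

Step 8 (enol triflate). Deprotonation at C8 would cause β-elimination of the carbonate, and the enolate oxygen may take over the Boc group. The fallback carries O7 as a silyl ether through the enolisation. It sets out from 11, which is silylated (TESOTf, 2,6-lutidine, CH2Cl2, −78 °C) to the triethylsilyl ether F4. Deprotonation of F4 with KHMDS in the presence of PhNTf2 (THF, −78 °C) should give the enol triflate F5. HF·pyridine then removes the silyl group to give the hydroxy enol triflate F6, and Boc2O/DMAP converts F6 into 13, where the route resumes.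

**Further compounds**

F1 | step 6 | 1-(trimethylsilyloxy)cyclopentene | C[Si](C)(C)OC1=CCCC1
F2 | step 6 | 1-(trichlorosilyloxy)cyclopentene | Cl[Si](Cl)(Cl)OC1=CCCC1
F3 | step 15 | 9-hydroxy analogue of 22 (C9 allylic alcohol, either C9 epimer) | CC(C)(C)[Si](C)(C)OCC[C@@]12OC(C)(C)O[C@H]([C@@H]1C(O)C=C2)[C@@H]3OC(C)(C)O[C@H]3CCCC(=O)OC
F4 | step 8 | 7-O-triethylsilyl ether of aldol 11 | O=C1CCC[C@H]1[C@@H](O[Si](CC)(CC)CC)[C@@H]2OC(C)(C)O[C@H]2CCCC(=O)OC
F5 | step 8 | 7-O-triethylsilyl enol triflate | O=S(=O)(OC1=CCC[C@H]1[C@@H](O[Si](CC)(CC)CC)[C@@H]2OC(C)(C)O[C@H]2CCCC(=O)OC)C(F)(F)F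
F6 | step 8 | 7-hydroxy enol triflate | O=S(=O)(OC1=CCC[C@H]1[C@@H](O)[C@@H]2OC(C)(C)O[C@H]2CCCC(=O)OC)C(F)(F)F
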